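## Retrosynthetic overview
1. 20 ⇒ 18. The last step is one head-to-tail cationic cascade of the complete acyclic C20 chain. Ring A closes first, then ring B, and the C8 cation is discharged by loss of Me3Si from C17 to give the exocyclic methylene. The lactone ring and its 14-acetate are carried through intact.
2. The initiator is the (3R)-hydroxy-(4S)-4,19-epoxide, the Payne-type isomer of the usual 3,4-epoxide. C5 displaces O19 at C4 with inversion, which gives the axial CH2OH (C19) next to the equatorial 3-OH.
3. 18 ⇒ 11 + 17 by cross-metathesis at C12=C13. Compound 17, which carries C14, comes from (S)-3-hydroxy-γ-butyrolactone.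
4. 11 ⇒ rac-10 by Sharpless kinetic-resolution epoxidation, which fixes C3 and C4. 10 ⇒ 1 by Johnson–Claisen rearrangement (E-C5=C10) and carbocupration–allylation (Z-allylsilane at C8=C9).

Assumption: positions in acyclic intermediates use the labdane numbering (C1–C20) of the target, and small commercial reagents that deliver atoms are listed under "Reagents that add atoms" and are not numbered.

## Route

Step 1
Reactants: 1 pent-4-yn-1-ol
Product: 2 pent-4-ynal
Conditions: TEMPO (5 mol%), PhI(OAc)2 (1.1 equiv), CH2Cl2, rt
Reagents that add atoms: none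
Why: The oxoammonium-catalysed (TEMPO) alcohol oxidation stops at the aldehyde and leaves the terminal alkyne alone, and no stereocentre is formed.

Step 2
Reactants: 2 pent-4-ynal
Product: 3 rac-2-methylhept-1-en-6-yn-3-ol
Conditions: CH2=C(CH3)MgBr (1.15 equiv), THF, −78 °C; aq. work-up
Reagents that add atoms: isopropenylmagnesium bromide, C=C(C)[Mg]Br
Why: Grignard 1,2-addition to the aldehyde outruns alkyne deprotonation at −78 °C, and the racemic carbinol centre is erased in the next step.

Step 3
Reactants: 3 rac-2-methylhept-1-en-6-yn-3-ol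
Product: 5 ethyl (4E)-4-methylnon-4-en-8-ynoate, via ketene acetal 4 (not isolated)
Conditions: MeC(OEt)3 (6 equiv), EtCO2H (5 mol%), 140 °C, EtOH distilled off
Reagents that add atoms: triethyl orthoacetate, CC(OCC)(OCC)OCC
Why: The Johnson–Claisen [3,3]-rearrangement runs through a chair in which the homopropargyl chain sits equatorial to avoid the 1,3-diaxial clash with OEt, so the trisubstituted C10=C5 alkene forms with E selectivity above 95:5.

Step 4
Reactants: 5 ethyl (4E)-4-methylnon-4-en-8-ynoate
Product: 7 ethyl (4E,8Z)-4-methyl-8-[(trimethylsilyl)methyl]dodeca-4,8,11-trienoate, via alkenylcopper 6 (not isolated)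
Conditions: Me3SiCH2MgCl (1.5 equiv), CuBr·SMe2 (1.5 equiv), Et2O/Me2S, −40 °C; add 5, −40 → 0 °C; allyl bromide (3 equiv), DMPU, −30 °C → rt
Reagents that add atoms: (trimethylsilyl)methylmagnesium chloride, C[Si](C)(C)C[Mg]Cl; allyl bromide, C=CCBr
Why: Normant carbocupration adds Me3SiCH2–Cu syn across the 1-alkyne with copper on the terminal carbon, and stereoretentive allylation then places CH2SiMe3 cis to the new C11 methylene, which is the geometry that makes C11 equatorial later, while the ester is inert to RCu.

Step 5
Reactants: 7 ethyl (4E,8Z)-4-methyl-8-[(trimethylsilyl)methyl]dodeca-4,8,11-trienoate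
Product: 10 rac-(6E,10Z)-2,6-dimethyl-10-[(trimethylsilyl)methyl]tetradeca-1,6,10,13-tetraen-3-ol, via aluminium hemiacetal 8 (not isolated), via trienal 9 (not isolated)
Conditions: iBu2AlH (1.05 equiv), CH2Cl2, −78 °C; then CH2=C(CH3)MgBr (2 equiv), THF, −78 → 0 °C; aq. Rochelle salt
Reagents that add atoms: isopropenylmagnesium bromide, C=C(C)[Mg]Br
Why: In this one-pot partial ester reduction and Grignard addition the stable tetrahedral aluminium hemiacetal releases the aldehyde only on warming, where it is trapped at once, and the new C3 carbinol is racemic and is resolved in step 6.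

Step 6
Reactants: 10 rac-(6E,10Z)-2,6-dimethyl-10-[(trimethylsilyl)methyl]tetradeca-1,6,10,13-tetraen-3-ol
Product: 11 (1R,4E,8Z)-4-methyl-1-[(2S)-2-methyloxiran-2-yl]-8-[(trimethylsilyl)methyl]dodeca-4,8,11-trien-1-ol
Conditions: Ti(OiPr)4 (0.15 equiv), D-(−)-diisopropyl tartrate (0.20 equiv), tBuOOH (0.5 equiv, decane), 4 Å MS, CH2Cl2, −20 °C, stopped at ca. 45% conversion
Reagents that add atoms: tert-butyl hydroperoxide, CC(C)(C)OO
Why: In this Sharpless kinetic-resolution epoxidation the D-(−)-tartrate catalyst consumes only the (3R)-alcohol and delivers oxygen to the face that gives the erythro (3R,4S)-epoxy alcohol, so C3 and C4 are fixed together, the undirected alkenes and the allylsilane are untouched, and unreacted (S)-10 is removed by chromatography.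

Step 7
Reactants: 12 (S)-3-hydroxy-γ-butyrolactone
Product: 14 (3S,4S)-3-[(dimethylamino)methyl]-4-hydroxyoxolan-2-one, via dilithio dianion 13 (not isolated)
Conditions: LiN(iPr)2 (commercial solution, 2.2 equiv), THF, −78 °C; CH2=NMe2+ I− (1.2 equiv), −78 → −20 °C; aq. work-up
Reagents that add atoms: Eschenmoser's salt (N,N-dimethylmethyleneiminium iodide), C=[N+](C)C.[I-]
Why: In this Mannich alkylation of the β-hydroxy-lactone dianion the alkoxide is too poor a leaving group for β-elimination, attack occurs trans to it (a centre lost in step 8), and C14 is retained from the chiral pool.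

Step 8
Reactants: 14 (3S,4S)-3-[(dimethylamino)methyl]-4-hydroxyoxolan-2-one
Product: 16 (4S)-4-hydroxy-3-methylideneoxolan-2-one, via ammonium iodide 15 (not isolated)
Conditions: MeI (3 equiv), MeOH, rt; then aq. NaHCO3/CH2Cl2, rt
Reagents that add atoms: none
Why: In this Eschenmoser methylenation quaternisation makes NMe3 by far the best β-leaving group, so the mild-base E1cB elimination gives the exocyclic methylene rather than losing the 14-hydroxyl, and C14 is not touched.

Step 9
Reactants: 16 (4S)-4-hydroxy-3-methylideneoxolan-2-one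
Product: 17 (3S)-4-methylidene-5-oxooxolan-3-yl acetate
Conditions: Ac2O (1.5 equiv), pyridine, CH2Cl2, 0 °C → rt, no DMAP
Reagents that add atoms: acetic anhydride, CC(=O)OC(C)=O
Why: This O-acylation with retention at C14 installs the only acetate of the target before any other hydroxyl exists, and leaving out nucleophilic catalysts avoids SN2' attack on the allylic acetate.

Step 10
Reactants: 11 (1R,4E,8Z)-4-methyl-1-[(2S)-2-methyloxiran-2-yl]-8-[(trimethylsilyl)methyl]dodeca-4,8,11-trien-1-ol; 17 (3S)-4-methylidene-5-oxooxolan-3-yl acetate (2.5 equiv)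
Product: 18 (3S,4E)-4-{(3Z,7E,11R)-11-hydroxy-8-methyl-11-[(2S)-2-methyloxiran-2-yl]-4-[(trimethylsilyl)methyl]undeca-3,7-dien-1-ylidene}-5-oxooxolan-3-yl acetate
Conditions: second-generation Hoveyda–Grubbs catalyst (7.5 mol%), 2,6-dichloro-1,4-benzoquinone (15 mol%), CH2Cl2, 40 °C, Ar sparge
Reagents that add atoms: none
Why: In this olefin cross-metathesis only the monosubstituted vinyl group initiates, the non-dimerising α-methylene lactone gives the thermodynamically preferred E-alkylidene lactone (H12 syn to C=O), the quinone suppresses Ru–H isomerisation of the skipped diene, and the few percent of ent-11 become a separable diastereomer.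

Step 11
Reactants: 18 (3S,4E)-4-{(3Z,7E,11R)-11-hydroxy-8-methyl-11-[(2S)-2-methyloxiran-2-yl]-4-[(trimethylsilyl)methyl]undeca-3,7-dien-1-ylidene}-5-oxooxolan-3-yl acetate
Product: 20 14-O-acetylandrographolide (CNP0077248.1), via chloroaluminium alkoxide chelate 19 (not isolated)
Conditions: MeAlCl2 (3.5 equiv, hexanes), CH2Cl2 (0.005 M), −78 °C, 1–2 h; aq. NaHCO3/Rochelle salt, −78 → 0 °C
Reagents that add atoms: none
Why: Proposed new method: MeAlCl2 first converts the 3-OH into an O–AlCl2 alkoxide (CH4 leaves, so no acid is released to protodesilylate), whose aluminium chelates the neighbouring epoxide oxygen O19 and holds O3 and O19 syn, which is the one conformer where C5 can attack C4 anti to O19 in a chair with O3 equatorial and where no C3 substituent is antiperiplanar for a semipinacol shift, so C4 is inverted to give axial CH2OH, anti-addition across the E-C5=C10 alkene and attack by C9 of the Z-allylsilane in a chair–chair array set C5, C10 and C9 (trans-decalin, equatorial C11), chloride removes Me3Si to give the 8(17)-methylene, and the electron-poor alkylidene lactone and its acetate only bind the excess Lewis acid; the closest known reaction type is the MeAlCl2-promoted epoxide-initiated cation–olefin polycyclisation terminated by an allylsilane, including cases with 2,2-disubstituted epoxides that leave a hydroxymethyl-bearing quaternary carbon.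

## Compound list
1 | pent-4-yn-1-ol | C#CCCCO | starting material
2 | pent-4-ynal | C#CCCC=O | intermediate
3 | rac-2-methylhept-1-en-6-yn-3-ol | C=C(C)C(O)CCC#C | intermediate
4 | 3-[(1-ethoxyethenyl)oxy]-2-methylhept-1-en-6-yne (ketene acetal, not isolated) | C=C(OCC)OC(CCC#C)C(C)=C | intermediate
5 | ethyl (4E)-4-methylnon-4-en-8-ynoate | CCOC(=O)CC/C(C)=C/CCC#C | intermediate
6 | alkenylcopper from syn-addition of Me3SiCH2Cu to 5, Cu cis to CH2SiMe3 (not isolated) | CCOC(=O)CC/C(C)=C/CC/C(C[Si](C)(C)C)=C/[Cu] | intermediate
7 | ethyl (4E,8Z)-4-methyl-8-[(trimethylsilyl)methyl]dodeca-4,8,11-trienoate | CCOC(=O)CC/C(C)=C/CC/C(C[Si](C)(C)C)=C/CC=C | intermediate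
8 | diisobutylaluminium hemiacetal of 7 (not isolated) | CCOC(O[Al](CC(C)C)CC(C)C)CC/C(C)=C/CC/C(C[Si](C)(C)C)=C/CC=C | intermediate
9 | (4E,8Z)-4-methyl-8-[(trimethylsilyl)methyl]dodeca-4,8,11-trienal (not isolated) | O=CCC/C(C)=C/CC/C(C[Si](C)(C)C)=C/CC=C | intermediate
10 | rac-(6E,10Z)-2,6-dimethyl-10-[(trimethylsilyl)methyl]tetradeca-1,6,10,13-tetraen-3-ol | C=C(C)C(O)CC/C(C)=C/CC/C(C[Si](C)(C)C)=C/CC=C | intermediate
11 | (1R,4E,8Z)-4-methyl-1-[(2S)-2-methyloxiran-2-yl]-8-[(trimethylsilyl)methyl]dodeca-4,8,11-trien-1-ol | C[C@]1(CO1)[C@H](O)CC/C(C)=C/CC/C(C[Si](C)(C)C)=C/CC=C | intermediate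
12 | (S)-3-hydroxy-γ-butyrolactone [(4S)-4-hydroxyoxolan-2-one] | O=C1C[C@H](O)CO1 | starting material
13 | dilithio alkoxide-enolate of 12 (not isolated) | [Li+].[Li+].[O-]C1=C[C@H]([O-])CO1 | intermediate
14 | (3S,4S)-3-[(dimethylamino)methyl]-4-hydroxyoxolan-2-one | CN(C)C[C@@H]1C(=O)OC[C@H]1O | intermediate
15 | [(3S,4S)-4-hydroxy-2-oxooxolan-3-yl]methyl-trimethylammonium iodide (not isolated) | C[N+](C)(C)C[C@@H]1C(=O)OC[C@H]1O.[I-] | intermediate
16 | (4S)-4-hydroxy-3-methylideneoxolan-2-one [(S)-tulipalin B] | C=C1C(=O)OC[C@H]1O | intermediate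
17 | (3S)-4-methylidene-5-oxooxolan-3-yl acetate | C=C1C(=O)OC[C@H]1OC(C)=O | intermediate
18 | (3S,4E)-4-{(3Z,7E,11R)-11-hydroxy-8-methyl-11-[(2S)-2-methyloxiran-2-yl]-4-[(trimethylsilyl)methyl]undeca-3,7-dien-1-ylidene}-5-oxooxolan-3-yl acetate | C[C@]1(CO1)[C@H](O)CC/C(C)=C/CC/C(C[Si](C)(C)C)=C/C/C=C2/C(=O)OC[C@H]2OC(C)=O | intermediate
19 | O3-dichloroaluminium alkoxide of 18, Al chelated by the epoxide oxygen (not isolated) | C[C@]1(CO1)[C@H](O[Al](Cl)Cl)CC/C(C)=C/CC/C(C[Si](C)(C)C)=C/C/C=C2/C(=O)OC[C@H]2OC(C)=O | intermediate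
20 | 14-O-acetylandrographolide, (3S,4E)-4-{2-[(1R,4aS,5R,6R,8aS)-6-hydroxy-5-(hydroxymethyl)-5,8a-dimethyl-2-methylidenedecahydronaphthalen-1-yl]ethylidene}-5-oxooxolan-3-yl acetate | C=C1CC[C@@H]2[C@](C)(CO)[C@H](O)CC[C@@]2(C)[C@@H]1C/C=C1/C(=O)OC[C@H]1OC(C)=O | target

## Step count and risks
Total step count: 11. Steps 1–6 build the chain, steps 7–9 build the lactone, and steps 10–11 are the union and the cascade.
Longest linear sequence: 8 (steps 1–6, 10, 11).

**Step 11 (cascade on the fully functionalised chain).**
- The likely failures are sequestration of MeAlCl2 by the lactone and acetate, chloride attack on the allylic acetate, Meinwald or chlorohydrin opening of the epoxide, and trapping of the C10 cation by O19.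
- The fallback sets out from 11 and comes back at 20. It separates the cascade from the sensitive side chain.
- Compound 11 alone is cyclised with MeAlCl2 (2 equiv, CH2Cl2, −78 °C). The Lewis acid then sees only the hydroxy-epoxide, and the product is the 9-allyl decalin diol F1.
- The side chain is attached last by cross-metathesis of the monosubstituted vinyl group of F1 with 17, using the second-generation Hoveyda–Grubbs catalyst and 2,6-dichlorobenzoquinone. The hindered 8(17)-methylene and the free diol are spectators, so this gives 20 directly.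

**Step 10 (cross-metathesis on the polyene).**
- The likely failures are ring closure of the C12 alkylidene onto C5=C10, isomerisation of the skipped diene, and slow turnover with the β-acetoxy-substituted lactone.
- The fallback sets out from 5 (with 17 as the second component) and comes back at 18. The union moves from C12=C13 to the C9–C11 bond and is made with copper chemistry.
- Compound 5 is reduced with iBu2AlH to (4E)-4-methylnon-4-en-8-ynal F2. This aldehyde takes up isopropenylmagnesium bromide to give the racemic enynol F3.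
- Separately, 17 is metathesised with a large excess of the simple olefin allyl bromide to give the allylic bromide F4.
- F3 is deprotonated with MeMgCl and carbocuprated with Me3SiCH2Cu as in step 4, giving the alkoxide-alkenylcopper F5.
- F5 is alkylated at −40 °C at the primary allylic bromide of F4. Attack at the fully substituted C13 is blocked. The product is the allylic alcohol F6 as a 1:1 mixture of C3 epimers.
- Sharpless epoxidation with D-(−)-diisopropyl tartrate converts only the (3R)-epimer and delivers 18.

**Step 4 (carbocupration with the sluggish Me3SiCH2Cu).**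
- The likely failures are low conversion and alkyne deprotonation.
- The fallback sets out from 5 and comes back at 7. It replaces carbometalation with halopalladation followed by cross-coupling.
- PdBr2(PhCN)2 (2 mol%) in excess allyl bromide effects syn-bromopalladation and allylation of the alkyne. This gives the (Z)-bromo-1,4-diene ester F7, with Br on C8 cis to the allyl group.
- Stereoretentive Negishi coupling with Me3SiCH2ZnCl and Pd(PPh3)4 in THF at 50 °C then gives 7.

## Further compounds
F1 | step 11 | (1R,2R,4aS,5R,8aS)-1-(hydroxymethyl)-1,4a-dimethyl-6-methylidene-5-(prop-2-en-1-yl)decahydronaphthalen-2-ol | C=C1CC[C@@H]2[C@](C)(CO)[C@H](O)CC[C@@]2(C)[C@@H]1CC=C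
F2 | step 10 | (4E)-4-methylnon-4-en-8-ynal | O=CCC/C(C)=C/CCC#C
F3 | step 10 | rac-(6E)-2,6-dimethylundeca-1,6-dien-10-yn-3-ol | C=C(C)C(O)CC/C(C)=C/CCC#C
F4 | step 10 | (3S,4E)-4-(2-bromoethylidene)-5-oxooxolan-3-yl acetate | BrC/C=C1/C(=O)OC[C@H]1OC(C)=O
F5 | step 10 | chloromagnesium alkoxide-alkenylcopper from F3 and Me3SiCH2Cu (not isolated) | C=C(C)C(O[Mg]Cl)CC/C(C)=C/CC/C(C[Si](C)(C)C)=C/[Cu]
F6 | step 10 | (3S,4E)-4-{(3Z,7E)-11-hydroxy-8,12-dimethyl-4-[(trimethylsilyl)methyl]trideca-3,7,12-trien-1-ylidene}-5-oxooxolan-3-yl acetate (C3 epimers) | C=C(C)C(O)CC/C(C)=C/CC/C(C[Si](C)(C)C)=C/C/C=C1/C(=O)OC[C@H]1OC(C)=O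
F7 | step 4 | ethyl (4E,8Z)-8-bromo-4-methyldodeca-4,8,11-trienoate | CCOC(=O)CC/C(C)=C/CC/C(Br)=C/CC=C
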